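Count this flask in mM of catalyst: by the step G + J -> D, each mM of J takes a mM of G out of the working round and leaves it as D.

| flask | E | Z | G | J | remark | time |
|---|---|---|---|---|---|---|
| elm | 0.25 M | 140 mM (held) | 19 mM | 42 mM | run made earlier |  |
| alder | 0.25 M | 140 mM (held) | 76 mM | 42 mM | run made earlier |  |
| ash | 0.50 M | 140 mM (held) | 38 mM | 42 mM | run made earlier |  |
| flask | 0.25 M | 140 mM (held) | 38 mM | 42 mM |  | 10 min |

- elm (time / min: Q / %): 1.33: 0.4; 2.50: 1.1; 4.00: 1.6; 5.00: 1.6; 6.00: 2.2; 8.00: 3.6
- alder (time / min: Q / %): 0.500: 1.1; 1.50: 4.3; 3.00: 10.9; 4.00: 17.2; 6.00: 30.1; 8.00: 44.5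
- ash (time / min: Q / %): 1.50: 0.8; 3.00: 1.8; 5.00: 4.1; 6.00: 4.9; 8.00: 5.7

(each reading ± 0.5 percentage points)

- as a solid, counted per litre of solution: E
- at the start none of L is dissolved
- the numbers in the tables scatter by 0.5 percentage points (one standard deviation)
- steps thought possible: Z <-> L; X + L + G -> G + Q; G + J -> D; E <-> X
- at the start none of E is in solution

- autumn: doubling the dissolution coefficient of E, all else as stated
- spring: doubling the solubility of E, all else as stated
- noon: doubling the saturation concentration of Z, all else as stated
- winter: doubling the amount of G, all else as stated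

- Q at 10 min, in percent of the E charged
- the change that raises the amount of Q at 10 min, in percent of the E charged most ("none" if none brings more than 2 percentage points) (autumn / spring / noon / winter / none)
- amount of Q at 10 min, in percent of the E charged, after autumn

First take the main step alone, X + L + G -> G + Q, with the dissolved gas L frozen at saturation. Alder is our gauge, because its G outnumbers its J, so 34.0 mM of G should survive. Its last two readings give a pace of 0.529 min⁻¹, in mM of Q per mM of surviving G. If all the flask's G worked at that pace, Q would reach 80.5%.

Now add J. The flask has a surplus s of 4.00 mM, the J charged less the G charged. G is therefore the limiting reagent of that side step, so we expect the round to fade and Q to end short of that figure. Winter is alder's recipe, with s at −34.0 mM, so winter is our choice.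

Last comes the dissolving of E. Ash has the flask's G and J with twice the E, so we assume its mM carry over. Its last reading becomes 11.4%, and its last slope carries this to 13.0%, our number.

The forecast gives 15.5% (10% to 19%), winter, and 16.5% after autumn (11% to 22%), holding that “J ties up much of the catalyst”. Our number is lower.

The flask gives 13.7%. The best change is winter, worth 45 percentage points, and autumn gives 22.0%, more than the forecast's figure.

    Z ⇌ L, rate k1*(csat - [L]) (kL = 7.37 min⁻¹)
    X + L + G → G + Q (k = 71.9 M⁻² min⁻¹)
    G + J → D (k = 26.0 M⁻¹ min⁻¹)
    E ⇌ X, rate k4*(cs4 - [X]) while solid is left; crystals form when [X] > cs4 (solubility = 0.200 M, k = 0.128 min⁻¹)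

The flask is not at rest at 10.0 min: G stands at 4.95%, E at 36.0% and J at 14%. The surplus reckons J's end at 9.52% of its charge, and at 100 min the flask holds J at 9.52% with G at 0%. In a neighbouring flask, the same but with 0.025 M of J, s is −13.0 mM, which reckons G at 34.2% of its charge; that neighbour shows 35.0% at 10.0 min, with J at 1.2%. In the flask itself, by 100 min, E stands at 0%, X at 76.9%, and Q has gone from 13.7% to 23.1%.

The numbers in the tables were computed with constants of no real substance, noise included.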